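**Plan**

- Retrosynthesis (dienone numbered C1 = carbonyl, C2 = allyl-bearing, C4 = quaternary, C5 = methoxy-bearing): cut the O–CH3 bond at C4; then the C4–alkenyl bond, leaving 2-allyl-5-methoxy-1,4-benzoquinone and an (E)-alkenyl metal; then the ring bond C1–C2, which unravels the quinone to a 4-alkynyl-4-hydroxycyclobutenone; then the carbinol–alkyne bond, leaving methyl semisquarate and pent-1-en-4-yne.
- Enabling feature: the ring run C1(=O)–C6H=C5(OMe)–C4(–O) is a latent 3-methoxycyclobutenone and C3H=C2(allyl) is a latent alkyne. Strain release of the four-membered ring as a ketene can therefore close the six-membered ring at C1–C2; the temporary four-membered ring is consumed in the event itself.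
- Forward order: the four-membered ring is bought as dimethyl squarate and trimmed, the alkyne is added, the cyclobutenone is opened and the quinone ring closed in one thermal event, the side chain is joined at the quinone carbonyl next to the methoxy carbon, and the carbinol is O-methylated.
- Stereochemistry: the single stereocentre (S at C4) is set in the alkenyl addition to the prochiral quinone carbonyl by a chiral titanium catalyst. The (E) alkene comes from syn-hydrozirconation of the arylpropyne and transfer with retention.

Key step: step 3

Assumption: the sense of face selection in the titanium-mediated alkenylation cannot be fixed on paper, so the ligand antipode that leads to the (S)-carbinol is to be identified in a first run and then used; both antipodes are accessible.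

Step 1
Reactants: 1 dimethyl squarate
Product: 3 3-methoxycyclobut-3-ene-1,2-dione (methyl semisquarate), via hydroxycyclobutenone 2 (not isolated)
Conditions: LiAlH(OtBu)3 (1.05 equiv), THF, −78 to −20 °C; then 2 M HCl, 0 °C to rt, one pot
Reagents that add atoms: water (from the aqueous acid; its oxygen becomes the new carbonyl oxygen), O
Why: Hydride should add once to one of the two equivalent vinylogous ester carbonyls, and acid then ionizes the new carbinol to an allyl cation that water captures at the methoxy-bearing terminus with loss of methanol (reduction followed by acid-induced 1,3-carbonyl transposition, the usual entry to alkyl semisquarates).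

Step 2
Reactants: 3 methyl semisquarate; 4 pent-1-en-4-yne
Product: 6 4-hydroxy-3-methoxy-4-(pent-4-en-1-yn-1-yl)cyclobut-2-en-1-one (racemic), via lithium acetylide 5 (not isolated)
Conditions: 4, n-BuLi (1.0 equiv), THF, −78 °C; then added to 3, THF, −78 °C; NH4Cl (aq)
Reagents that add atoms: none
Why: The lithium acetylide should add 1,2 to the ketone-like carbonyl next to the methoxy-bearing carbon, because the other carbonyl is deactivated as a vinylogous ester (acetylide 1,2-addition to a cyclobutenedione); the new carbinol centre is racemic and is erased in step 3.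

Step 3
Reactants: 6 4-hydroxy-3-methoxy-4-(pent-4-en-1-yn-1-yl)cyclobut-2-en-1-one
Product: 8 2-allyl-5-methoxy-1,4-benzoquinone, via alkynyl vinylketene 7 (not isolated)
Conditions: degassed p-xylene (0.02 M), 138 °C, 15–30 min
Reagents that add atoms: none
Why: Heating should trigger conrotatory 4π ring opening of the strained cyclobutenone, the hydroxyl rotating outward so that the alkyne is held cis to the new ketene in the (3Z)-dienynyl ketene 7. The ketene carbon (future C1) then bonds to the remote, allyl-bearing alkyne carbon (future C2), a 6-endo-dig closure that gives the six-membered ring as a phenoxyl/aryl 1,4-diradical, and transfer of the hydroxyl hydrogen to the ring carbon radical delivers the quinone. The closest known reaction type is the Moore rearrangement of 4-alkynyl-4-hydroxycyclobutenones to 1,4-benzoquinones. No stereocentre is formed; the racemic carbinol centre of 6 becomes the prochiral quinone carbonyl C4. The step needs outward torquoselectivity of the hydroxyl and six- over five-membered closure; the first is secured by the donor oxygen on the breaking bond, the second by the alkyl, non-radical-stabilising substituent on the alkyne. The substitution pattern (allyl next to the ketene-derived carbonyl, methoxy para to allyl, hydrogen at C3 and C6) is fixed by the connectivity of 6 and needs no further control.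

Step 4
Reactants: 9 4-iodo-1,2-dimethoxybenzene; 10 propyne
Product: 11 1,2-dimethoxy-4-(prop-1-yn-1-yl)benzene
Conditions: Pd(PPh3)2Cl2 (2 mol %), CuI (4 mol %), Et3N, THF, propyne (excess, THF solution), rt to 40 °C, sealed vessel
Reagents that add atoms: none
Why: Sonogashira coupling of an aryl iodide with a terminal alkyne under palladium/copper catalysis.

Step 5
Reactants: 11 1,2-dimethoxy-4-(prop-1-yn-1-yl)benzene; 8 2-allyl-5-methoxy-1,4-benzoquinone
Product: 14 (S)-2-allyl-4-hydroxy-5-methoxy-4-[(E)-1-(3,4-dimethoxyphenyl)prop-1-en-2-yl]cyclohexa-2,5-dien-1-one, via alkenylzirconocene chloride 12 (not isolated), via alkenyl(methyl)zinc 13 (not isolated)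
Conditions: Cp2Zr(H)Cl (0.95 equiv relative to 11), CH2Cl2, rt; solvent change to PhMe; ZnMe2, −78 °C; C2-symmetric bis(sulfonamide) diol ligand from trans-cyclohexane-1,2-diamine and camphor-10-sulfonyl chloride with both ketones reduced to exo alcohols (10 mol %), Ti(OiPr)4 (1.2 equiv); then 8, −20 °C to rt; NH4Cl (aq)
Reagents that add atoms: none
Why: Proposed new method: syn-hydrozirconation of 11 should put zirconium on the less hindered methyl-bearing carbon and hydrogen on the aryl-bearing carbon, transmetalation to zinc keeps the alkene geometry, and a chiral titanium bis(sulfonamide) diolate then binds the more electrophilic quinone carbonyl C4 (the other carbonyl is a vinylogous ester; C4=O can also chelate through the neighbouring methoxy oxygen) and hands the alkenyl group, in preference to methyl, to one face, the faces being told apart by the methoxy-bearing versus unsubstituted flank of that carbonyl, which sets C4 as (S); the closest known reaction type is the ligand-controlled titanium-mediated asymmetric addition of alkenylzinc reagents to ketones, including 2-substituted cyclic enones, and the site selectivity follows the known 1,2-addition of organometallics to the carbonyl next to the methoxy-bearing carbon of methoxy-p-benzoquinones.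

Step 6
Reactants: 14 (S)-2-allyl-4-hydroxy-5-methoxy-4-[(E)-1-(3,4-dimethoxyphenyl)prop-1-en-2-yl]cyclohexa-2,5-dien-1-one
Product: 16 (S)-2-allyl-4-[(E)-1-(3,4-dimethoxyphenyl)prop-1-en-2-yl]-4,5-dimethoxycyclohexa-2,5-dien-1-one, via sodium alkoxide 15 (not isolated)
Conditions: NaH (1.2 equiv), THF/DMF, 0 °C; MeI (3 equiv), 0 °C to rt
Reagents that add atoms: iodomethane, CI
Why: Williamson ether synthesis on the tertiary alkoxide; the dienone has no enolizable hydrogen, so only oxygen is deprotonated, and the stereocentre bears no hydrogen and cannot epimerize.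

**Compound list**

1 | dimethyl squarate (3,4-dimethoxycyclobut-3-ene-1,2-dione) | COC1=C(OC)C(=O)C1=O | starting material
2 | 4-hydroxy-2,3-dimethoxycyclobut-2-en-1-one (racemic, not isolated) | COC1=C(OC)C(O)C1=O | intermediate
3 | 3-methoxycyclobut-3-ene-1,2-dione (methyl semisquarate) | COC1=CC(=O)C1=O | intermediate
4 | pent-1-en-4-yne | C=CCC#C | starting material
5 | lithium pent-4-en-1-yn-1-ide (not isolated) | [Li]C#CCC=C | intermediate
6 | 4-hydroxy-3-methoxy-4-(pent-4-en-1-yn-1-yl)cyclobut-2-en-1-one (racemic) | COC1=CC(=O)C1(O)C#CCC=C | intermediate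
7 | (3Z)-4-hydroxy-3-methoxynona-1,3,8-trien-5-yn-1-one (alkynyl vinylketene, not isolated) | O=C=C/C(OC)=C(/O)C#CCC=C | intermediate
8 | 2-allyl-5-methoxy-1,4-benzoquinone | C=CCC1=CC(=O)C(OC)=CC1=O | intermediate
9 | 4-iodo-1,2-dimethoxybenzene | COc1ccc(I)cc1OC | starting material
10 | propyne | CC#C | starting material
11 | 1,2-dimethoxy-4-(prop-1-yn-1-yl)benzene | CC#Cc1ccc(OC)c(OC)c1 | intermediate
12 | chloro[(E)-1-(3,4-dimethoxyphenyl)prop-1-en-2-yl]bis(cyclopentadienyl)zirconium (aryl trans to zirconium, not isolated) | C/C(=C\c1ccc(OC)c(OC)c1)[Zr+2]Cl.[cH-]1cccc1.[cH-]1cccc1 | intermediate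
13 | [(E)-1-(3,4-dimethoxyphenyl)prop-1-en-2-yl](methyl)zinc (aryl trans to zinc, not isolated) | C/C(=C\c1ccc(OC)c(OC)c1)[Zn]C | intermediate
14 | (S)-2-allyl-4-hydroxy-5-methoxy-4-[(E)-1-(3,4-dimethoxyphenyl)prop-1-en-2-yl]cyclohexa-2,5-dien-1-one | C=CCC1=C[C@](O)(/C(C)=C/c2ccc(OC)c(OC)c2)C(OC)=CC1=O | intermediate
15 | sodium alkoxide of 14 (not isolated) | C=CCC1=C[C@]([O-])(/C(C)=C/c2ccc(OC)c(OC)c2)C(OC)=CC1=O.[Na+] | intermediate
16 | (S)-2-allyl-4-[(E)-1-(3,4-dimethoxyphenyl)prop-1-en-2-yl]-4,5-dimethoxycyclohexa-2,5-dien-1-one | C=CCC1=C[C@](OC)(/C(C)=C/c2ccc(OC)c(OC)c2)C(OC)=CC1=O | target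

Total step count: 6. Longest linear sequence: 5 steps (steps 1, 2, 3, 5 and 6, from dimethyl squarate).

**Steps most likely to fail**

Step 5 (proposed new method). The quinone is an oxidant, so electron transfer from the organozinc or zirconocene species may reduce it or alkylate it on oxygen. Methyl may transfer in place of alkenyl, the catalyst may bind the more basic vinylogous ester carbonyl, and face discrimination between the methoxy and hydrogen flanks may be weak. The fallback uses known chemistry only and sets out from 11 and 8. Copper-catalysed borylation and protonation of 11 (B2pin2, CuCl, Xantphos, NaOtBu, MeOH, THF, rt) should give (Z)-2-[1-(3,4-dimethoxyphenyl)prop-1-en-2-yl]-4,4,5,5-tetramethyl-1,3,2-dioxaborolane F1, with boron on the carbon remote from the aryl group by syn addition. Iododeboronation with retention (NaOH, I2, THF/water, 0 °C) should give (E)-4-(2-iodoprop-1-en-1-yl)-1,2-dimethoxybenzene F2. Iodine–lithium exchange (t-BuLi, 2 equiv, THF, −78 °C) gives [(Z)-1-(3,4-dimethoxyphenyl)prop-1-en-2-yl]lithium F3 (aryl trans to lithium), which at −78 °C should add to the carbonyl of 8 next to the methoxy carbon to give racemic 2-allyl-4-hydroxy-5-methoxy-4-[(E)-1-(3,4-dimethoxyphenyl)prop-1-en-2-yl]cyclohexa-2,5-dien-1-one F4. Separation of the enantiomers of F4 on a chiral stationary phase brings the route back at 14.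

Step 3. The ketene may be captured by the free tertiary hydroxyl of a second molecule or by adventitious water and then oligomerize, or the hydrogen shift that ends the cascade may lag behind decay of the diradical. The fallback sets out from 6 and changes the migrating group. Silylation (Me3SiCl, Et3N, CH2Cl2, 0 °C) gives 3-methoxy-4-(pent-4-en-1-yn-1-yl)-4-[(trimethylsilyl)oxy]cyclobut-2-en-1-one F5. Thermolysis in p-xylene should then give, by the same ring opening and closure with silyl transfer from oxygen to the ring carbon radical, 2-allyl-5-methoxy-3-(trimethylsilyl)-1,4-benzoquinone F6. Protodesilylation (CF3CO2H, CH2Cl2, rt) brings the route back at 8.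

Step 2. The skipped enyne carries a doubly activated CH2 group, so metalation or the basic addition medium may cause propargyl–allenyl isomerization or a second deprotonation, which erodes the 1,2-addition. The fallback sets out from 3 and installs the allyl group after the carbinol is made. HC≡CMgBr (THF, −78 °C) should add to the same carbonyl to give 4-ethynyl-4-hydroxy-3-methoxycyclobut-2-en-1-one F7. Copper-catalysed coupling of the terminal alkyne with allyl bromide (CuI, K2CO3, Bu4NI, DMF, rt) under mildly basic conditions brings the route back at 6.

**Further compounds**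

F1 | step 5 | (Z)-2-[1-(3,4-dimethoxyphenyl)prop-1-en-2-yl]-4,4,5,5-tetramethyl-1,3,2-dioxaborolane | C/C(=C\c1ccc(OC)c(OC)c1)B1OC(C)(C)C(C)(C)O1
F2 | step 5 | (E)-4-(2-iodoprop-1-en-1-yl)-1,2-dimethoxybenzene | C/C(I)=C\c1ccc(OC)c(OC)c1
F3 | step 5 | [(Z)-1-(3,4-dimethoxyphenyl)prop-1-en-2-yl]lithium | [Li]/C(C)=C/c1ccc(OC)c(OC)c1
F4 | step 5 | racemic 2-allyl-4-hydroxy-5-methoxy-4-[(E)-1-(3,4-dimethoxyphenyl)prop-1-en-2-yl]cyclohexa-2,5-dien-1-one | C=CCC1=CC(O)(/C(C)=C/c2ccc(OC)c(OC)c2)C(OC)=CC1=O
F5 | step 3 | 3-methoxy-4-(pent-4-en-1-yn-1-yl)-4-[(trimethylsilyl)oxy]cyclobut-2-en-1-one (racemic) | COC1=CC(=O)C1(O[Si](C)(C)C)C#CCC=C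
F6 | step 3 | 2-allyl-5-methoxy-3-(trimethylsilyl)-1,4-benzoquinone | C=CCC1=C([Si](C)(C)C)C(=O)C(OC)=CC1=O
F7 | step 2 | 4-ethynyl-4-hydroxy-3-methoxycyclobut-2-en-1-one (racemic) | COC1=CC(=O)C1(O)C#C
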